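## Structural features

Locants follow a 4,5,6,7-tetrahydroindole (N1, C2, C3, C3a, C4, C5, C6, C7, C7a); Cα is the methyl-bearing carbon of the fused lactone, C3′ and C5′ are the methyl-bearing and oxygen-bearing carbons of the pendant lactone. The target is pentacyclic: a pyrrole (ring A) is fused along N1–C7a to an azepane (ring B, four methylenes from N1 to C7) and along C3a–C7a to a cyclohexane (ring C). Ring C carries a cis-fused α-methyl-γ-butyrolactone (ring D, C5–O–C(=O)–Cα–C4) and an ethyl group at C6, and C2 carries a second α-methyl-γ-butyrolactone (ring E) through C5′. Five stereocentres are contiguous (C7, C6, C5, C4, Cα): the azepane bond at C7 and the ethyl at C6 are trans, the ethyl and the C5 oxygen are cis, ring D is cis-fused, and the Cα methyl sits on the concave face, cis to C3a. The other two (C5′ and C3′, mutually cis) lie beyond the flat pyrrole and receive no control from the core. Fragile elements are the electron-rich pyrrole, the pyrrolylic C5′–O bond (which ionises easily to an azafulvenium ion) and both lactone α-centres; Cα holds what is presumably the less stable configuration and must not meet base once set. The real difficulty is ring D with its contra-steric methyl next to a pyrrolylic methine, together with absolute control in a core whose only handles are C5 and the pyrrole. The key step uses the fact that C4 is a pyrrolylic carbon of ring C next to the carbinol C5: with an axial 2-diazopropanoate on the C5 oxygen, the C4–H bond cis to C5–O is 1,5 to the diazo carbon, so a carbenoid there can insert and form the Cα–C4 bond and ring D.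

## Logic of the disconnections

30 ⇒ 29. The C3′ stereocentre is removed by returning to a C3′=CH2 group. Hydrogen should add to the nearly flat lactone from the face away from the pyrrole, which gives the 3′,5′-cis relation. The forward step must not cleave the pyrrolylic C5′–O bond or move the double bond into the ring.

29 ⇒ 26 + 27. The C5′–C4′ bond and the acyl C–O bond of ring E are cut. C5′ has no neighbouring stereocentre, so it has to come from a catalyst-controlled addition to an aldehyde. This removes ring E and reduces the problem to a C2 aldehyde plus a four-carbon acrylate unit. The forward step must add to the Si face and lactonise without acid or strong base.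

26 ⇒ 22. The C2–CHO bond is exchanged for a C2–CO2t-Bu bond. The ester is the blocking group that protects the pyrrole during the carbenoid step. The forward step must remove the ester, lose CO2 and formylate the freed α-position in acid without touching ring D.

22 ⇒ 20. Only the Cα–H bond changes, by inversion. The insertion is expected to put the methyl on the convex face, so the required concave methyl is assigned to a separate enolate protonation. The forward step needs proton delivery from the convex face only.

20 ⇒ 19 (key). The Cα–C4 bond is cut. Cα and C4 are 1,5 across the ester, the C4–H bond is pyrrolylic, and a cis ring fusion is the only geometric possibility. Ring D and two stereocentres are traded for an ester on a secondary alcohol. The carbenoid must insert faster than it undergoes 1,2-hydride shift, attacks C7–H or attacks the pyrrole.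

19 ⇒ 18 ⇒ 16 + 17. The C=N2 unit and then the acyl C–O bond are cut. A propanoate cannot be diazotised directly, so an acetyl group activates the α-carbon and is lost during diazo transfer. The forward acylation must succeed on a hindered axial alcohol.

16 ⇒ 15. The C5–H bond is cut. A bulky hydride attacking equatorially gives the axial alcohol cis to the ethyl group. The geometry of this alcohol decides which C–H bonds the later carbenoid can reach.

15 ⇒ 14. The C6–C7 bond is cut. C7 is the carbon a pyrrole nitrogen can stabilise as a cation and C6 is the enol carbon of the ketone, so the polarity is natural. Ring C and both stereocentres fall away and the precursor may be racemic. The forward step must be enantioconvergent and trans-selective.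

14 ⇒ 12. The carbinol goes back to a ring ketone and the side-chain ketone to a nitro group. Hydride cannot distinguish two ketones in favour of the conjugated one, so the side-chain ketone is kept masked until the ring ketone is reduced. The unmasking must be non-acidic so that the ionisable carbinol survives.

12 ⇒ 10. The C9–C9a acyl bond (pyrrole numbering of the bicycle) is cut. The tether can reach only that one pyrrole carbon. The forward acylation must spare the tert-butyl ester.

10 ⇒ 8 ⇒ 6 + 7. The acid is returned to its ethyl ester and the C–C single bond to the nitroalkene, then the C=C bond is cut. The four carbons of 7 supply C5, C6 and the ethyl group, and the nitro carbon becomes C5.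

6 ⇒ 4 + 5. The N–C bond is cut; alkylation must precede nitroalkane formation because a nitronate would compete for the bromide.

4 ⇒ 3 ⇒ 1. The tert-butyl ester is returned to the trichloromethyl ketone and the C4–CHO bond is cut. The acyl group of 1 directs the formyl group to C4.

## Other disconnections considered

Alternative 1: Both N1–C(α) bonds of ring A are cut, which also opens ring B at nitrogen. The precursor is the azido keto aldehyde A1, a cyclohexanone whose ketone carbon becomes C7a and whose acetaldehyde arm supplies C3 and C2. In the forward step PPh3 reduces the azide (Staudinger), the amine condenses with ring ketone and aldehyde, and AcOH completes a Paal–Knorr closure to the tricyclic ketal A2.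
- In favour: two rings and two C–N bonds form in one robust condensation; the pyrrole appears late; no azafulvenium ion is involved.
- Against: A2 has a free C2, so a later carbenoid would face an unblocked, nucleophilic α-position. C7 sits α to the condensing ketone and may epimerise. A1 is a cyclohexanone with four different substituents that must be built and rendered enantiopure. The ketal still has to be removed, C5 reduced and ring D annulated.
- Comparison: this alternative addresses rings A and B and is complementary to the carbenoid plan. It is better in the reliability of its ring-forming event and in avoiding an unprecedented enantioselective step. It is equal in still needing a ring D annulation. It is probably worse in step count, because A1 needs a long stereocontrolled preparation.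

Alternative 2: The C4–C3a bond is cut. The precursor A3 is a pyrroloazepine whose C7 carries a CH(Et) group bonded to the γ-carbon of an α-methylbutenolide. In the forward step Sc(OTf)3 activates the butenolide, the pyrrole β-carbon adds to its β-carbon (6-exo-trig), and α-protonation gives the tetracycle A4, which has the structure of 24.
- In favour: ring C, C4 and Cα form in one step. The enolate is protonated from the convex face, which gives the concave methyl directly; here the alternative is better than the chosen plan, which needs a separate correction. No diazo compound or blocking ester is needed, so A4 is about three steps from the target against five.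
- Against: the C5/C6/C7 triad must be assembled on an open chain with no ring to relay stereochemistry. An α-substituted butenolide is a weak, reversible acceptor. The unblocked pyrrole α-position can react intermolecularly under Lewis acid.
- Comparison: mechanistically it is a Friedel–Crafts conjugate addition against a C–H insertion; both enforce the cis fusion through the tether. The chosen plan is stronger where this one is weak: the three ring C centres come from ring conformation (thermodynamic trans, equatorial hydride attack). The end game of Alternative 2 is shorter, but its route to A3 is likely longer and less certain.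

Alternative 3: The C6–C7 bond is cut. The precursor is the racemic carbinol A5 (the structure of 14). A chiral N-triflylphosphoramide ionises it to an azafulvenium ion that the ketone enol captures, giving the trans ketone A6 (the structure of 15).
- In favour: it is the only one of these disconnections that creates absolute configuration, and it does so catalytically from a racemate while closing ring C and setting two centres.
- Against: it lacks precedent on this substrate class, the enantioselectivity is uncertain, and it leaves ring D untouched.
- Comparison: it is an upstream partner, not a rival; the chosen route uses this closure as step 8 and hangs the carbenoid step on its product. As a centrepiece it is equal in bonds, rings and stereocentres formed and better in being enantio-determining. The carbenoid step is better precedented and solves the harder ring D. If ring D were instead built classically on A6 (enolate alkylation at C4, reduction, lactonisation, methylation), the step count would be about equal.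

Key step: step 12

Remark on catalyst sense: in step 8 the face, and hence (7R), is chosen by the catalyst enantiomer. The enantiomer of the chiral catalyst in step 15 is written on the assumption that it leads to (5′S); if this catalyst favours the other face, its mirror image is used and nothing else changes.

Remark on Cα: the insertion is assumed to leave the Cα methyl on the convex face, so 20 is written as the (αR) epimer; step 13 converges either Cα epimer on the configuration of the target.

Step 1
Reactants: 1 2-(trichloroacetyl)pyrrole
Product: 3 4-formyl-2-(trichloroacetyl)pyrrole, via chloro ether 2 (not isolated)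
Conditions: Cl2CHOMe, AlCl3, CH2Cl2–MeNO2, −20 °C → rt; H2O
Reagents that add atoms: dichloromethyl methyl ether, COC(Cl)Cl; water, O
Why: Friedel–Crafts (Rieche) formylation; the 2-acyl group directs the electrophile to C4, and the α-chloro ether is hydrolysed to the aldehyde on work-up.

Step 2
Reactants: 3 4-formyl-2-(trichloroacetyl)pyrrole
Product: 4 tert-butyl 4-formyl-1H-pyrrole-2-carboxylate
Conditions: KOt-Bu (2.2 equiv), THF, 0 °C → rt
Reagents that add atoms: potassium tert-butoxide, CC(C)(C)[O-].[K+]
Why: Haloform-type cleavage: the alkoxide adds to the trichloromethyl ketone and CCl3− leaves; the aldehyde has no α-hydrogen and is deactivated in the pyrrolide anion.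

Step 3
Reactants: 4 tert-butyl 4-formyl-1H-pyrrole-2-carboxylate; 5 ethyl 5-bromopentanoate
Product: 6 tert-butyl 1-(5-ethoxy-5-oxopentyl)-4-formylpyrrole-2-carboxylate
Conditions: K2CO3, DMF, 50 °C
Reagents that add atoms: none
Why: SN2 N-alkylation of a pyrrole N–H acidified by two acceptor groups; it is done before any nitroalkane is present, because a nitronate would compete for the bromide.

Step 4
Reactants: 6 tert-butyl 1-(5-ethoxy-5-oxopentyl)-4-formylpyrrole-2-carboxylate; 7 1-nitrobutane
Product: 8 tert-butyl 1-(5-ethoxy-5-oxopentyl)-4-[(E)-2-nitropent-1-enyl]pyrrole-2-carboxylate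
Conditions: NH4OAc, 1-nitrobutane (excess), toluene, 100 °C
Reagents that add atoms: none
Why: Henry (nitroaldol) condensation with dehydration, as for indole-3-carbaldehydes with nitroalkanes; the alkene geometry is irrelevant because it is reduced next.

Step 5
Reactants: 8 tert-butyl 1-(5-ethoxy-5-oxopentyl)-4-[(E)-2-nitropent-1-enyl]pyrrole-2-carboxylate
Product: 10 5-[2-(tert-butoxycarbonyl)-4-(2-nitropentyl)pyrrol-1-yl]pentanoic acid (racemic), via nitro ester 9 (not isolated)
Conditions: NaBH4, THF–EtOH, 0 °C; then LiOH, H2O, rt; AcOH to pH 5
Reagents that add atoms: lithium hydroxide, [Li+].[OH-]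
Why: Conjugate hydride reduction of the nitroalkene, then saponification of the primary alkyl ester only (the tert-butyl ester resists hydroxide); the nitronate is reprotonated at pH 5, below the acidity needed for a Nef reaction.

Step 6
Reactants: 10 5-[2-(tert-butoxycarbonyl)-4-(2-nitropentyl)pyrrol-1-yl]pentanoic acid (racemic)
Product: 12 tert-butyl 1-(2-nitropentyl)-9-oxo-6,7,8,9-tetrahydro-5H-pyrrolo[1,2-a]azepine-3-carboxylate (racemic), via mixed anhydride 11 (not isolated)
Conditions: (CF3CO)2O (1.2 equiv), CH2Cl2 (0.02 M), 0 °C → rt
Reagents that add atoms: none
Why: Intramolecular Friedel–Crafts acylation through the mixed trifluoroacetic anhydride; the tether reaches only the free α-carbon next to nitrogen, and the saturated nitroalkyl group leaves the ring nucleophilic while masking the future ketone.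

Step 7
Reactants: 12 tert-butyl 1-(2-nitropentyl)-9-oxo-6,7,8,9-tetrahydro-5H-pyrrolo[1,2-a]azepine-3-carboxylate (racemic)
Product: 14 tert-butyl 9-hydroxy-1-(2-oxopentyl)-6,7,8,9-tetrahydro-5H-pyrrolo[1,2-a]azepine-3-carboxylate (racemic), via nitro alcohol 13 (not isolated)
Conditions: NaBH4, MeOH, 0 °C → rt; acetone; then K2CO3, 30% H2O2, rt
Reagents that add atoms: hydrogen peroxide, OO
Why: Borohydride reduces the only ketone present, and the oxidative Nef reaction of the nitronate with basic peroxide then unmasks the side-chain ketone without acid, so the ionisable carbinol survives and no two-ketone selectivity problem arises.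

Step 8
Reactants: 14 tert-butyl 9-hydroxy-1-(2-oxopentyl)-6,7,8,9-tetrahydro-5H-pyrrolo[1,2-a]azepine-3-carboxylate (racemic)
Product: 15 N1,C7-tetramethylene-bridged tert-butyl (6R,7R)-6-ethyl-5-oxo-4,5,6,7-tetrahydroindole-2-carboxylate (tricyclic ketone; ethyl trans to the azepane bond at C7)
Conditions: 3,3′-bis(2,4,6-triisopropylphenyl)-1,1′-binaphthyl-2,2′-diyl N-triflylphosphoramide (5 mol %) of the handedness required for (7R), toluene, 5 Å MS, −20 °C → rt
Reagents that add atoms: none
Why: Proposed new method: the strong chiral acid should ionise either enantiomer of the carbinol to one planar N-alkyl azafulvenium ion held as a contact ion pair with the phosphoramide anion, which also binds the enol of the 2-oxopentyl chain, so that the enol carbon adds to one face of the cation in a 6-endo-trig closure open only to the propyl-side α-carbon (the pyrrolylic α-carbon would give a four-membered ring); the closest known reaction type is the chiral phosphoric acid- or N-triflylphosphoramide-catalysed SN1 substitution of indol-3-yl and pyrrol-2-yl carbinols by enamides, enols and 1,3-dicarbonyls, not yet shown for an intramolecular simple-ketone enol on a secondary alkyl pyrrolyl cation; C7 is set by the catalyst, and C6 follows through a chair-like transition state with equatorial ethyl and stays trans because it can equilibrate through the enol.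

Step 9
Reactants: 15 tricyclic ketone (6R,7R)
Product: 16 N1,C7-tetramethylene-bridged tert-butyl (5S,6R,7R)-6-ethyl-5-hydroxy-4,5,6,7-tetrahydroindole-2-carboxylate (hydroxyl axial and cis to ethyl)
Conditions: LiBH(s-Bu)3, THF, −78 °C; aqueous work-up
Reagents that add atoms: none
Why: The bulky trialkylborohydride attacks the cyclohexanone along the equatorial trajectory and gives the axial alcohol cis to the equatorial ethyl group (substrate control); the hindered, vinylogous-carbamate ester is inert at −78 °C.

Step 10
Reactants: 16 axial alcohol (5S,6R,7R); 17 ethyl 2-methyl-3-oxobutanoate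
Product: 18 2-methyl-3-oxobutanoate ester of 16 at the C5 oxygen (both configurations at the ester α-carbon)
Conditions: DMAP (0.3 equiv), toluene, reflux, 4 Å MS
Reagents that add atoms: none
Why: DMAP-promoted transesterification of a β-keto ester, which runs through an acylketene and therefore acylates even a hindered axial alcohol; the new α-centre is destroyed in the next step.

Step 11
Reactants: 18 2-methyl-3-oxobutanoate ester of 16
Product: 19 2-diazopropanoate ester of 16 at the C5 oxygen (5S,6R,7R)
Conditions: 4-acetamidobenzenesulfonyl azide, DBU, MeCN, 0 °C → rt
Reagents that add atoms: 4-acetamidobenzenesulfonyl azide, CC(=O)Nc1ccc(cc1)S(=O)(=O)N=[N+]=[N-]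
Why: Deacylative Regitz diazo transfer: the enolate of the 2-methyl-β-keto ester adds to the sulfonyl azide and the adduct fragments with loss of N-acetylsulfonamide, the standard entry to α-alkyl α-diazo esters.

Step 12
Reactants: 19 2-diazopropanoate ester (5S,6R,7R)
Product: 20 tetracyclic lactone (4S,5R,6R,7R,αR): ring D cis-fused across C4–C5 with the Cα methyl on the convex face and tert-butyl ester at C2
Conditions: Rh2(O2CCPh3)4 (2 mol %), CH2Cl2, −40 °C → 0 °C
Reagents that add atoms: none
Why: Rh2(O2CCPh3)4 should expel N2 from 19 and form an electrophilic rhodium carbenoid whose carbon takes up the C4–H bond lying cis to the ester oxygen in one concerted, asynchronous event (hydride shift to the carbenoid carbon, C–C bond formation on the rhodium side, release of the catalyst) with retention at C4. The closest known reaction type is the dirhodium tetracarboxylate-catalysed 1,5 C–H insertion of cyclohexyl α-diazo esters to cis-fused γ-butyrolactones, with bulky triphenylacetate ligands and low temperature as the known answer to β-hydride migration in α-alkyl carbenoids. Ring D closes as a five-membered ring by 1,5 insertion through a six-centre array (carbenoid carbon, carbonyl carbon, oxygen, C5, C4, H), and only a cis fusion is possible because the axial C5–O bond is gauche to the equatorial C4–H but anti to the axial C4–H and to the C6–H. C4 is therefore set by the configuration of C5 (substrate control, retention). Cα is set by the orientation of the carbenoid in the transition state: the ligand wall of the catalyst should turn to the open side next to the axial C4–H and away from C3a, which leaves the methyl group on the convex face, hence the (αR) assignment that step 13 corrects. The step needs site selectivity against the 1,3-diaxial C7–H (a bridged six-membered lactone) and the ethyl C–H bonds, and chemoselectivity against 1,2-hydride shift to the acrylate and against attack on the pyrrole. The 1,5 geometry and pyrrolylic activation of the target bond, the triphenylacetate ligands and the ester-deactivated, C2-blocked pyrrole are what should secure this.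

Step 13
Reactants: 20 tetracyclic lactone (αR)
Product: 22 tetracyclic lactone (4S,5R,6R,7R,αS): Cα methyl on the concave face cis to C3a and tert-butyl ester at C2, via lithium enolate 21 (not isolated)
Conditions: LiN(i-Pr)2, THF, −78 → −40 °C; then 2,6-di-tert-butyl-4-methylphenol, −78 °C
Reagents that add atoms: none
Why: Enolisation and kinetic protonation: the bulky phenol can reach the planar enolate of the cis-fused bicycle only from the convex face, which pushes the methyl group to the concave face; the lactone α-hydrogen is the only acidic C–H, and either Cα epimer converges on 22.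

Step 14
Reactants: 22 tetracyclic lactone (αS)
Product: 26 C2-formyl tetracyclic lactone (4S,5R,6R,7R,αS), via C2 carboxylic acid 23 (not isolated), via C2-unsubstituted pyrrole 24 (not isolated), via C2 diethyl acetal 25 (not isolated)
Conditions: CF3CO2H, rt; then HC(OEt)3, 0 °C; H2O, NaHCO3
Reagents that add atoms: triethyl orthoformate, CCOC(OCC)OCC; water, O
Why: Acidolysis of the tert-butyl ester, protodecarboxylation of the pyrrole-2-carboxylic acid by ipso-protonation, and electrophilic formylation of the freed α-position by the dialkoxycarbenium ion in the same flask; acid does not enolise the lactone, so Cα is safe.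

Step 15
Reactants: 26 C2-formyl tetracyclic lactone; 27 ethyl 2-(bromomethyl)acrylate
Product: 29 C2-[(5′S)-3′-methylene-2′-oxotetrahydrofuran-5′-yl] tetracyclic lactone, via silyl ether 28 (not isolated)
Conditions: CrCl2 (10 mol %), (S,S)-3,6-diphenyl-1,8-bis(4-isopropyl-4,5-dihydrooxazol-2-yl)-9H-carbazole (12 mol %), Mn, Me3SiCl, i-Pr2NEt, THF, rt; then Bu4NF, THF, −40 °C; pH 7 buffer
Reagents that add atoms: none
Why: Catalytic asymmetric Nozaki–Hiyama–Kishi-type 2-(alkoxycarbonyl)allylation: the allylchromium species adds to the Si face of the aldehyde under ligand control, since the core stereocentres are too remote to interfere; fluoride then frees the alkoxide, which closes ring E on the acrylate ester at low temperature without acid.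

Step 16
Reactants: 29 α-methylene lactone (5′S)
Product: 30 bisdehydroneotuberostemonine (4S,5R,6R,7R,αS,3′S,5′S)
Conditions: H2 (1 atm), RhCl(PPh3)3 (5 mol %), toluene–EtOH, rt
Reagents that add atoms: none
Why: Homogeneous hydrogenation of the 1,1-disubstituted alkene from the lactone face anti to the pyrrolyl group at C5′ gives the 3′,5′-cis lactone; the rhodium phosphine catalyst is chosen because it neither hydrogenolyses the pyrrolylic C–O bond nor isomerises the alkene into the ring.

## Compound list

1 | 2-(trichloroacetyl)pyrrole | O=C(c1ccc[nH]1)C(Cl)(Cl)Cl | starting material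
2 | 4-[chloro(methoxy)methyl]-2-(trichloroacetyl)pyrrole | COC(Cl)c1c[nH]c(C(=O)C(Cl)(Cl)Cl)c1 | intermediate
3 | 4-formyl-2-(trichloroacetyl)pyrrole | O=Cc1c[nH]c(C(=O)C(Cl)(Cl)Cl)c1 | intermediate
4 | tert-butyl 4-formyl-1H-pyrrole-2-carboxylate | CC(C)(C)OC(=O)c1cc(C=O)c[nH]1 | intermediate
5 | ethyl 5-bromopentanoate | CCOC(=O)CCCCBr | starting material
6 | tert-butyl 1-(5-ethoxy-5-oxopentyl)-4-formylpyrrole-2-carboxylate | CCOC(=O)CCCCn1cc(C=O)cc1C(=O)OC(C)(C)C | intermediate
7 | 1-nitrobutane | CCCC[N+](=O)[O-] | starting material
8 | tert-butyl 1-(5-ethoxy-5-oxopentyl)-4-[(E)-2-nitropent-1-enyl]pyrrole-2-carboxylate | CCC/C(=C\c1cn(CCCCC(=O)OCC)c(C(=O)OC(C)(C)C)c1)[N+](=O)[O-] | intermediate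
9 | tert-butyl 1-(5-ethoxy-5-oxopentyl)-4-(2-nitropentyl)pyrrole-2-carboxylate (racemic) | CCCC(Cc1cn(CCCCC(=O)OCC)c(C(=O)OC(C)(C)C)c1)[N+](=O)[O-] | intermediate
10 | 5-[2-(tert-butoxycarbonyl)-4-(2-nitropentyl)pyrrol-1-yl]pentanoic acid (racemic) | CCCC(Cc1cn(CCCCC(=O)O)c(C(=O)OC(C)(C)C)c1)[N+](=O)[O-] | intermediate
11 | mixed anhydride of 10 with trifluoroacetic acid | CCCC(Cc1cn(CCCCC(=O)OC(=O)C(F)(F)F)c(C(=O)OC(C)(C)C)c1)[N+](=O)[O-] | intermediate
12 | tert-butyl 1-(2-nitropentyl)-9-oxo-6,7,8,9-tetrahydro-5H-pyrrolo[1,2-a]azepine-3-carboxylate (racemic) | CCCC(Cc1cc(C(=O)OC(C)(C)C)n2CCCCC(=O)c12)[N+](=O)[O-] | intermediate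
13 | tert-butyl 9-hydroxy-1-(2-nitropentyl)-6,7,8,9-tetrahydro-5H-pyrrolo[1,2-a]azepine-3-carboxylate (diastereomer mixture) | CCCC(Cc1cc(C(=O)OC(C)(C)C)n2CCCCC(O)c12)[N+](=O)[O-] | intermediate
14 | tert-butyl 9-hydroxy-1-(2-oxopentyl)-6,7,8,9-tetrahydro-5H-pyrrolo[1,2-a]azepine-3-carboxylate (racemic) | CCCC(=O)Cc1cc(C(=O)OC(C)(C)C)n2CCCCC(O)c12 | intermediate
15 | N1,C7-tetramethylene-bridged tert-butyl (6R,7R)-6-ethyl-5-oxo-4,5,6,7-tetrahydroindole-2-carboxylate | CC[C@H]1C(=O)Cc2cc(C(=O)OC(C)(C)C)n3c2[C@@H]1CCCC3 | intermediate
16 | N1,C7-tetramethylene-bridged tert-butyl (5S,6R,7R)-6-ethyl-5-hydroxy-4,5,6,7-tetrahydroindole-2-carboxylate | CC[C@H]1[C@@H](O)Cc2cc(C(=O)OC(C)(C)C)n3c2[C@@H]1CCCC3 | intermediate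
17 | ethyl 2-methyl-3-oxobutanoate | CCOC(=O)C(C)C(C)=O | starting material
18 | 2-methyl-3-oxobutanoate ester of 16 | CC[C@H]1[C@@H](OC(=O)C(C)C(C)=O)Cc2cc(C(=O)OC(C)(C)C)n3c2[C@@H]1CCCC3 | intermediate
19 | 2-diazopropanoate ester of 16 | CC[C@H]1[C@@H](OC(=O)C(C)=[N+]=[N-])Cc2cc(C(=O)OC(C)(C)C)n3c2[C@@H]1CCCC3 | intermediate
20 | tetracyclic lactone, (4S,5R,6R,7R,αR), methyl convex, tert-butyl ester at C2 | CC[C@H]1[C@H]2OC(=O)[C@H](C)[C@H]2c2cc(C(=O)OC(C)(C)C)n3c2[C@@H]1CCCC3 | intermediate
21 | lithium enolate of 20 | CC[C@H]1[C@H]2OC([O-])=C(C)[C@H]2c2cc(C(=O)OC(C)(C)C)n3c2[C@@H]1CCCC3.[Li+] | intermediate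
22 | tetracyclic lactone, (4S,5R,6R,7R,αS), methyl concave, tert-butyl ester at C2 | CC[C@H]1[C@H]2OC(=O)[C@@H](C)[C@H]2c2cc(C(=O)OC(C)(C)C)n3c2[C@@H]1CCCC3 | intermediate
23 | C2 carboxylic acid of the tetracyclic lactone | CC[C@H]1[C@H]2OC(=O)[C@@H](C)[C@H]2c2cc(C(=O)O)n3c2[C@@H]1CCCC3 | intermediate
24 | C2-unsubstituted tetracyclic lactone | CC[C@H]1[C@H]2OC(=O)[C@@H](C)[C@H]2c2ccn3c2[C@@H]1CCCC3 | intermediate
25 | C2 diethyl acetal of the tetracyclic lactone | CC[C@H]1[C@H]2OC(=O)[C@@H](C)[C@H]2c2cc(C(OCC)OCC)n3c2[C@@H]1CCCC3 | intermediate
26 | C2-formyl tetracyclic lactone | CC[C@H]1[C@H]2OC(=O)[C@@H](C)[C@H]2c2cc(C=O)n3c2[C@@H]1CCCC3 | intermediate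
27 | ethyl 2-(bromomethyl)acrylate | C=C(CBr)C(=O)OCC | starting material
28 | (S)-trimethylsilyl ether of the homoallylic alcohol from 26 and 27 | CC[C@H]1[C@H]2OC(=O)[C@@H](C)[C@H]2c2cc([C@H](CC(=C)C(=O)OCC)O[Si](C)(C)C)n3c2[C@@H]1CCCC3 | intermediate
29 | (5′S)-α-methylene lactone | CC[C@H]1[C@H]2OC(=O)[C@@H](C)[C@H]2c2cc([C@@H]3CC(=C)C(=O)O3)n3c2[C@@H]1CCCC3 | intermediate
30 | bisdehydroneotuberostemonine | CC[C@H]1[C@H]2OC(=O)[C@@H](C)[C@H]2c2cc([C@@H]3C[C@H](C)C(=O)O3)n3c2[C@@H]1CCCC3 | target

## Step count and least certain steps

Total step count: 16. Longest linear sequence: 16 steps, from 1; the route is fully linear.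

Step 8 (bears the label). The most likely failure is insufficient facial discrimination of the flat cation by the chiral anion, or erosion of enantiopurity by acid-mediated reversible ring opening, because the cation is a secondary alkyl azafulvenium with little to bind. The fallback sets out from 14. The closure is run without asymmetric induction, with diphenyl phosphate (10 mol %) in toluene at rt, an ordinary acid-catalysed dehydrative alkylation of a ketone by a heteroaryl carbinol; it should give the racemic trans ketone F1. Preparative chromatography on a chiral stationary phase then separates 15 from its mirror image F2, and the route is rejoined at 15.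

Step 12 (key step). The most likely failure is 1,2-hydride migration in the α-methyl carbenoid outrunning insertion, or insertion at the 1,3-diaxial, tertiary and pyrrolylic C7–H bond. The fallback leaves carbenoid chemistry and sets out from 15. LiN(SiMe3)2 (THF, −78 °C) and ethyl iodoacetate alkylate the pyrrolylic α-carbon C4, and DBU equilibrates the product to the equatorial keto ester F3. LiBH(s-Bu)3 (−78 °C → rt) then gives the axial alkoxide, which closes onto the ester to the lactone lacking the Cα methyl, F4. LiN(i-Pr)2 followed by MeI methylates its enolate from the convex face and the route is rejoined at 20.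

Step 13. The most likely failure is incomplete removal of the concave α-hydrogen or proton delivery to both faces of the enolate, because the protonation is against the thermodynamic preference. The fallback sets out from 20 and passes through enolate 21. PhSeCl at −78 °C should add selenium from the convex face to give the Cα-phenylselanyl lactone F5. Bu3SnH with azobisisobutyronitrile (toluene, 80 °C) then replaces selenium by hydrogen through a planar radical that the bulky tin hydride can reach only from the convex face, and the route is rejoined at 22.

Step 6. The most likely failure is acidolysis of the tert-butyl ester by the liberated trifluoroacetic acid followed by decarboxylation, combined with slow acylation of the ester-deactivated ring. The fallback sets out from 10. Coupling with dimethylamine (carbodiimide, CH2Cl2) gives the dimethylamide F6. Activation with (CF3SO2)2O and 2-fluoropyridine (CH2Cl2, −78 → 0 °C), a buffered Vilsmeier-type cyclisation, gives the cyclic iminium triflate F7. Aqueous NaHCO3 hydrolyses it and the route is rejoined at 12.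

Step 15. The most likely failure is weak catalyst control at an electron-rich heteroaryl aldehyde, or ionisation of the pyrrolylic silyl ether under the Lewis-acidic conditions with loss of configuration at C5′. The fallback sets out from 26 and 27. A zinc-mediated Barbier–Reformatsky reaction (Zn, THF, aqueous NH4Cl, rt) lactonises in the flask and gives 29 together with its C5′ epimer F8. Chromatography separates them and the route is rejoined at 29.

## Further compounds

F1 | step 8 | racemic trans tricyclic ketone (15 with its mirror image) | CC[C@H]1C(=O)Cc2cc(C(=O)OC(C)(C)C)n3c2[C@@H]1CCCC3.CC[C@@H]1C(=O)Cc2cc(C(=O)OC(C)(C)C)n3c2[C@H]1CCCC3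
F2 | step 8 | (6S,7S) enantiomer of 15 | CC[C@@H]1C(=O)Cc2cc(C(=O)OC(C)(C)C)n3c2[C@H]1CCCC3
F3 | step 12 | C4-(2-ethoxy-2-oxoethyl) derivative of 15, substituent equatorial | CC[C@H]1C(=O)[C@@H](CC(=O)OCC)c2cc(C(=O)OC(C)(C)C)n3c2[C@@H]1CCCC3
F4 | step 12 | cis-fused tetracyclic lactone lacking the Cα methyl | CC[C@H]1[C@H]2OC(=O)C[C@H]2c2cc(C(=O)OC(C)(C)C)n3c2[C@@H]1CCCC3
F5 | step 13 | Cα-phenylselanyl tetracyclic lactone, selenium convex | CC[C@H]1[C@H]2OC(=O)[C@](C)([Se]c3ccccc3)[C@H]2c2cc(C(=O)OC(C)(C)C)n3c2[C@@H]1CCCC3
F6 | step 6 | N,N-dimethylamide of 10 | CCCC(Cc1cn(CCCCC(=O)N(C)C)c(C(=O)OC(C)(C)C)c1)[N+](=O)[O-]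
F7 | step 6 | cyclic 9-(dimethyliminio)pyrroloazepine triflate | CCCC(Cc1cc(C(=O)OC(C)(C)C)n2CCCCC(=[N+](C)C)c12)[N+](=O)[O-].[O-]S(=O)(=O)C(F)(F)F
F8 | step 15 | (5′R) epimer of 29 | CC[C@H]1[C@H]2OC(=O)[C@@H](C)[C@H]2c2cc([C@H]3CC(=C)C(=O)O3)n3c2[C@@H]1CCCC3
A1 | alternative 1 | azido keto aldehyde with ketal at the future C5 | CC[C@H]1C2(OCCO2)CC(CC=O)C(=O)[C@@H]1CCCCN=[N+]=[N-]
A2 | alternative 1 | tricyclic pyrroloazepine ketal | CC[C@H]1C2(OCCO2)Cc2ccn3c2[C@@H]1CCCC3
A3 | alternative 2 | pyrroloazepine carrying the CH(Et)-linked α-methylbutenolide at C7 | CC[C@H]([C@H]1CCCCn2cccc12)[C@H]1OC(=O)C(C)=C1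
A4 | alternative 2 | tetracyclic core lacking the pendant lactone | CC[C@H]1[C@H]2OC(=O)[C@@H](C)[C@H]2c2ccn3c2[C@@H]1CCCC3
A5 | alternative 3 | racemic carbinol with the 2-oxopentyl chain | CCCC(=O)Cc1cc(C(=O)OC(C)(C)C)n2CCCCC(O)c12
A6 | alternative 3 | trans tricyclic ketone | CC[C@H]1C(=O)Cc2cc(C(=O)OC(C)(C)C)n3c2[C@@H]1CCCC3
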